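**Strategy**

Ring A is grown on the ring B oxygen instead of being coupled to it. The feature exploited is the 1,3,5-pattern of ring A: C2–OH, C6–OAr and C4–CH3 are mutually meta and the still unsubstituted C1 sits between the two oxygens, exactly what annulation of a vinylketene onto an ynol ether produces. Warming the ring B aryl ethynyl ether with 3-methylcyclobutenone creates C1–C2, C5–C6 and C2–C3 and releases ring A as its free C2 phenol in a single operation. The precursor is the ethynyl ether of a 2,6-disubstituted phenol carrying an aryl OTIPS at C2' and a CH2OTIPS at C6'. The C1 ester follows by lithiation between the two oxygens.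

Key step: step 10

Numbering: ring A is C1 (CO2CH3), C2 (OH), C3 (H), C4 (CH3), C5 (H), C6 (O-aryl). Ring B is C1' (ether O), C2' (OH), C3' (H), C4' (OCH3), C5' (H), C6' (CH2OAc).

Remark on the way to the precursor: both TIPS groups are installed only after the dichlorovinyl ether is in place. A phenoxide next to an aryl silyl ether would allow O-to-O silyl migration during the basic vinylation. A THP acetal, which cannot migrate, covers C2'–O in that step.

Remark on the endgame: the two TIPS ethers leave at different times, the alkyl one with acid and the aryl one with buffered fluoride. Acetylation therefore never meets a reactive free phenol. The C2' phenoxide is also never exposed to base beside the C1 ester, which avoids Smiles rearrangement and lactonisation.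

Assumption: the target is achiral as drawn. The only descriptors in the route are the (E)-alkene of the dichlorovinyl ethers and two transient racemic centres (the THP acetal carbon and C4 of the vinylcyclobutenone).

**Route**

Step 1
Reactants: 1 2-hydroxy-5-methoxybenzaldehyde
Product: 2 3-bromo-2-hydroxy-5-methoxybenzaldehyde
Conditions: Br2, NaOAc, AcOH, rt
Reagents that add atoms: bromine, BrBr
Why: Electrophilic aromatic bromination in which the free hydroxyl is the strongest director and its para position carries OCH3, so bromine enters the open ortho position C3 (the future C2').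

Step 2
Reactants: 2 3-bromo-2-hydroxy-5-methoxybenzaldehyde
Product: 3 2,3-dihydroxy-5-methoxybenzaldehyde
Conditions: aq. NaOH, Cu powder (cat.), reflux, N2; then HCl to pH 2
Reagents that add atoms: sodium hydroxide, [Na+].[OH-]
Why: Copper-mediated Ullmann-type hydrolysis of an ortho-halophenoxide, the transformation that converts 5-bromovanillin into 5-hydroxyvanillin, with the phenoxide form shielding the aldehyde from Cannizzaro disproportionation and N2 preventing catechol oxidation.

Step 3
Reactants: 3 2,3-dihydroxy-5-methoxybenzaldehyde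
Product: 4 (±)-2-hydroxy-5-methoxy-3-(tetrahydropyran-2-yloxy)benzaldehyde
Conditions: 3,4-dihydro-2H-pyran, PPTS (cat.), CH2Cl2, rt
Reagents that add atoms: 3,4-dihydro-2H-pyran, C1=COCCC1
Why: Acid-catalysed tetrahydropyranylation is reversible and spares the C2 hydroxyl, which is locked in a hydrogen bond to the formyl oxygen, so only the C3 hydroxyl is acetalised, the new acetal carbon being racemic and removed in step 5.

Step 4
Reactants: 4 (±)-2-hydroxy-5-methoxy-3-(tetrahydropyran-2-yloxy)benzaldehyde; 5 trichloroethylene
Product: 7 (±)-2-[(E)-1,2-dichlorovinyloxy]-5-methoxy-3-(tetrahydropyran-2-yloxy)benzaldehyde, via dichloroacetylene 6 (not isolated)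
Conditions: K2CO3, DMF, 65 °C, N2
Reagents that add atoms: none
Why: Base-mediated O-dichlorovinylation, known for salicylaldehydes, in which K2CO3 dehydrochlorinates 5 to 6 and anti addition of the phenoxide followed by protonation gives only the (E)-alkene.

Step 5
Reactants: 7 (±)-2-[(E)-1,2-dichlorovinyloxy]-5-methoxy-3-(tetrahydropyran-2-yloxy)benzaldehyde
Product: 9 2-[(E)-1,2-dichlorovinyloxy]-3-(hydroxymethyl)-5-methoxyphenol, via THP-protected benzylic alcohol 8 (not isolated)
Conditions: NaBH4, MeOH, 0 °C; then 2 M HCl to pH 1–2, rt
Reagents that add atoms: none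
Why: Chemoselective borohydride reduction of the aldehyde is followed in the same flask by acid-catalysed acetal exchange of the very labile aryl THP ether, conditions mild enough to leave the electron-poor dichlorovinyl ether and the weakly ionisable benzylic alcohol untouched.

Step 6
Reactants: 9 2-[(E)-1,2-dichlorovinyloxy]-3-(hydroxymethyl)-5-methoxyphenol
Product: 10 2-[(E)-1,2-dichlorovinyloxy]-5-methoxy-1-(triisopropylsilyloxy)-3-(triisopropylsilyloxymethyl)benzene
Conditions: TIPSOTf (2.3 equiv), 2,6-lutidine, CH2Cl2, 0 °C to rt
Reagents that add atoms: triisopropylsilyl trifluoromethanesulfonate, CC(C)[Si](OS(=O)(=O)C(F)(F)F)(C(C)C)C(C)C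
Why: Standard silylation with a silyl triflate protects the phenol and the primary alcohol in one operation, and the weak hindered base never generates a phenoxide that could attack the neighbouring dichlorovinyl ether.

Step 7
Reactants: 10 2-[(E)-1,2-dichlorovinyloxy]-5-methoxy-1-(triisopropylsilyloxy)-3-(triisopropylsilyloxymethyl)benzene
Product: 13 2-ethynyloxy-5-methoxy-1-(triisopropylsilyloxy)-3-(triisopropylsilyloxymethyl)benzene, via chloroethynyl ether 11 (not isolated), via lithium acetylide 12 (not isolated)
Conditions: n-BuLi (2.5 equiv), THF, −78 to −40 °C; H2O, −78 °C; quick filtration over Et3N-deactivated silica, used at once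
Reagents that add atoms: none
Why: This is the established conversion of aryl dichlorovinyl ethers into ynol ethers, in which lithiation of the vinylic C–H and loss of LiCl give 11, chlorine–lithium exchange gives 12 and cold protonation frees the terminal alkyne, while TIPS ethers resist n-BuLi.

Step 8
Reactants: 14 propyne; 15 trichloroacetyl chloride
Product: 17 4,4-dichloro-3-methylcyclobut-2-en-1-one, via dichloroketene 16 (not isolated)
Conditions: Zn–Cu couple, Et2O–DME, 0 °C to rt, dry-ice condenser
Reagents that add atoms: none
Why: Zinc dechlorinates the acid chloride to dichloroketene, which undergoes the known [2+2] cycloaddition with a terminal alkyne, the terminal alkyne carbon bonding to the ketene carbonyl carbon so that the methyl group ends at C3.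

Step 9
Reactants: 17 4,4-dichloro-3-methylcyclobut-2-en-1-one
Product: 18 3-methylcyclobut-2-en-1-one
Conditions: Zn dust, AcOH, TMEDA, EtOH, 0 °C to rt; careful distillation, kept as a toluene solution
Reagents that add atoms: none
Why: Reductive dechlorination of an α,α-dichloroketone by zinc is buffered by AcOH–TMEDA so that the sensitive, volatile cyclobutenone is neither isomerised nor opened.

Step 10
Reactants: 13 2-ethynyloxy-5-methoxy-1-(triisopropylsilyloxy)-3-(triisopropylsilyloxymethyl)benzene; 18 3-methylcyclobut-2-en-1-one
Product: 23 3-[4-methoxy-2-(triisopropylsilyloxy)-6-(triisopropylsilyloxymethyl)phenoxy]-5-methylphenol, via isopropenylketene 19 (not isolated), via vinylcyclobutenone 20 (not isolated), via dienylketene 21 (not isolated), via cyclohexadienone 22 (not isolated)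
Conditions: 18 (1.5 equiv, added in portions), toluene, sealed tube, 80 °C, then 110 °C
Reagents that add atoms: none
Why: At 80 °C 18 opens reversibly by a conrotatory 4π process to ketene 19, whose C=C=O unit is captured by the electron-rich alkyne of 13 in a [2+2] cycloaddition (C1–C2 and C5–C6) to give 20. Further heating opens 20 by a second 4π process to 21, and ring A closes by disrotatory 6π electrocyclisation (C2–C3) to dienone 22, which tautomerises irreversibly to phenol 23. This is the Danheiser benzannulation, established for alkoxy- and siloxyacetylenes, and 13 is an aryl member of the same ynol ether class. The only selectivity needed is regiochemical: oxygen donation makes the terminal CH of 13 the nucleophilic carbon, it bonds to the ketene carbonyl carbon, and the aryloxy group therefore ends meta to the new hydroxyl with C1–H between them and the methyl meta to both. No stereocentre remains in 23, since the racemic one in 20 is erased on ring opening. Ether 13 should tolerate the heating because it has no sp3 β-hydrogen for retro-ene fragmentation and both positions ortho to its oxygen are blocked.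

Step 11
Reactants: 23 3-[4-methoxy-2-(triisopropylsilyloxy)-6-(triisopropylsilyloxymethyl)phenoxy]-5-methylphenol
Product: 24 MOM ether of 23 (1-methoxymethoxy-3-aryloxy-5-methylbenzene)
Conditions: MOMCl, i-Pr2NEt, CH2Cl2, 0 °C to rt
Reagents that add atoms: chloromethyl methyl ether, COCCl
Why: Williamson-type O-alkylation of the only free hydroxyl under amine base installs a chelating directing group and leaves both silyl ethers untouched.

Step 12
Reactants: 24 MOM ether of 23
Product: 26 methyl 2-(methoxymethoxy)-4-methyl-6-[4-methoxy-2-(triisopropylsilyloxy)-6-(triisopropylsilyloxymethyl)phenoxy]benzoate, via C1 aryllithium 25 (not isolated)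
Conditions: n-BuLi (1.2 equiv), THF, −78 to 0 °C; ClCO2CH3 (3 equiv), −78 °C to rt
Reagents that add atoms: methyl chloroformate, COC(=O)Cl
Why: In this directed ortho-metalation C1–H lies between the chelating OMOM and the acidifying OAr and is lithiated first, ring B being protected because the bulky non-coordinating OTIPS shields C3' and C5' has only a methoxy neighbour, and the resulting 2,6-disubstituted ester resists a second addition.

Step 13
Reactants: 26 methyl 2-(methoxymethoxy)-4-methyl-6-[4-methoxy-2-(triisopropylsilyloxy)-6-(triisopropylsilyloxymethyl)phenoxy]benzoate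
Product: 27 methyl 2-hydroxy-6-[2-(hydroxymethyl)-4-methoxy-6-(triisopropylsilyloxy)phenoxy]-4-methylbenzoate
Conditions: conc. HCl (1% v/v, cat.), MeOH–THF, 40 °C
Reagents that add atoms: none
Why: Acid-catalysed methanolysis cleaves the aryl MOM acetal and the primary alkyl TIPS ether while an aryl TIPS ether is far slower under acid, and methanol as solvent makes any ester exchange degenerate and disfavours lactonisation.

Step 14
Reactants: 27 methyl 2-hydroxy-6-[2-(hydroxymethyl)-4-methoxy-6-(triisopropylsilyloxy)phenoxy]-4-methylbenzoate
Product: 28 methyl 2-[2-(acetoxymethyl)-4-methoxy-6-(triisopropylsilyloxy)phenoxy]-6-hydroxy-4-methylbenzoate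
Conditions: Ac2O (1.1 equiv), pyridine, CH2Cl2, 0 °C to rt, no DMAP
Reagents that add atoms: acetic anhydride, CC(=O)OC(C)=O
Why: Chemoselective acetylation takes the primary benzylic alcohol because the only free phenol (C2–OH) is hydrogen-bonded to the ortho ester and poorly nucleophilic, while C2'–O is still silylated.

Step 15
Reactants: 28 methyl 2-[2-(acetoxymethyl)-4-methoxy-6-(triisopropylsilyloxy)phenoxy]-6-hydroxy-4-methylbenzoate
Product: 29 betaethrin A
Conditions: Bu4NF, AcOH (1:1), THF, 0 °C
Reagents that add atoms: none
Why: Fluoride cleavage of an aryl silyl ether is fast at 0 °C, and the AcOH buffer protonates the liberated C2' phenoxide at once so that Smiles rearrangement, attack on the C1 ester and acetate loss are avoided.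

**Compound list**

1 | 2-hydroxy-5-methoxybenzaldehyde | COc1ccc(O)c(C=O)c1 | starting material
2 | 3-bromo-2-hydroxy-5-methoxybenzaldehyde | COc1cc(Br)c(O)c(C=O)c1 | intermediate
3 | 2,3-dihydroxy-5-methoxybenzaldehyde | COc1cc(O)c(O)c(C=O)c1 | intermediate
4 | (±)-2-hydroxy-5-methoxy-3-(tetrahydropyran-2-yloxy)benzaldehyde | COc1cc(OC2CCCCO2)c(O)c(C=O)c1 | intermediate
5 | trichloroethylene | ClC=C(Cl)Cl | starting material
6 | dichloroacetylene (in situ) | ClC#CCl | intermediate
7 | (±)-2-[(E)-1,2-dichlorovinyloxy]-5-methoxy-3-(tetrahydropyran-2-yloxy)benzaldehyde | COc1cc(OC2CCCCO2)c(O/C(Cl)=C\Cl)c(C=O)c1 | intermediate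
8 | (±)-{2-[(E)-1,2-dichlorovinyloxy]-5-methoxy-3-(tetrahydropyran-2-yloxy)phenyl}methanol (in situ) | COc1cc(OC2CCCCO2)c(O/C(Cl)=C\Cl)c(CO)c1 | intermediate
9 | 2-[(E)-1,2-dichlorovinyloxy]-3-(hydroxymethyl)-5-methoxyphenol | COc1cc(O)c(O/C(Cl)=C\Cl)c(CO)c1 | intermediate
10 | 2-[(E)-1,2-dichlorovinyloxy]-5-methoxy-1-(triisopropylsilyloxy)-3-(triisopropylsilyloxymethyl)benzene | COc1cc(O[Si](C(C)C)(C(C)C)C(C)C)c(O/C(Cl)=C\Cl)c(CO[Si](C(C)C)(C(C)C)C(C)C)c1 | intermediate
11 | chloroethynyl ether of ring B (in situ) | ClC#COc1c(O[Si](C(C)C)(C(C)C)C(C)C)cc(OC)cc1CO[Si](C(C)C)(C(C)C)C(C)C | intermediate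
12 | lithium acetylide of the ring B ynol ether (in situ) | [Li]C#COc1c(O[Si](C(C)C)(C(C)C)C(C)C)cc(OC)cc1CO[Si](C(C)C)(C(C)C)C(C)C | intermediate
13 | 2-ethynyloxy-5-methoxy-1-(triisopropylsilyloxy)-3-(triisopropylsilyloxymethyl)benzene | C#COc1c(O[Si](C(C)C)(C(C)C)C(C)C)cc(OC)cc1CO[Si](C(C)C)(C(C)C)C(C)C | intermediate
14 | propyne | CC#C | starting material
15 | trichloroacetyl chloride | ClC(Cl)(Cl)C(Cl)=O | starting material
16 | dichloroketene (in situ) | ClC(Cl)=C=O | intermediate
17 | 4,4-dichloro-3-methylcyclobut-2-en-1-one | CC1=CC(=O)C1(Cl)Cl | intermediate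
18 | 3-methylcyclobut-2-en-1-one | CC1=CC(=O)C1 | intermediate
19 | isopropenylketene (in situ) | CC(=C)C=C=O | intermediate
20 | (±)-3-aryloxy-4-(prop-1-en-2-yl)cyclobut-2-en-1-one (in situ) | O=C1C=C(Oc2c(O[Si](C(C)C)(C(C)C)C(C)C)cc(OC)cc2CO[Si](C(C)C)(C(C)C)C(C)C)C1C(C)=C | intermediate
21 | 3-aryloxy-5-methylhexa-1,3,5-trien-1-one, ketene and isopropenyl termini cis (in situ) | O=C=C/C(Oc1c(O[Si](C(C)C)(C(C)C)C(C)C)cc(OC)cc1CO[Si](C(C)C)(C(C)C)C(C)C)=C\C(C)=C | intermediate
22 | 3-aryloxy-5-methylcyclohexa-2,4-dien-1-one (in situ) | O=C1C=C(Oc2c(O[Si](C(C)C)(C(C)C)C(C)C)cc(OC)cc2CO[Si](C(C)C)(C(C)C)C(C)C)C=C(C)C1 | intermediate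
23 | 3-[4-methoxy-2-(triisopropylsilyloxy)-6-(triisopropylsilyloxymethyl)phenoxy]-5-methylphenol | Cc1cc(O)cc(Oc2c(O[Si](C(C)C)(C(C)C)C(C)C)cc(OC)cc2CO[Si](C(C)C)(C(C)C)C(C)C)c1 | intermediate
24 | MOM ether of 23 | COCOc1cc(C)cc(Oc2c(O[Si](C(C)C)(C(C)C)C(C)C)cc(OC)cc2CO[Si](C(C)C)(C(C)C)C(C)C)c1 | intermediate
25 | C1 aryllithium of 24 (in situ) | [Li]c1c(OCOC)cc(C)cc1Oc1c(O[Si](C(C)C)(C(C)C)C(C)C)cc(OC)cc1CO[Si](C(C)C)(C(C)C)C(C)C | intermediate
26 | methyl 2-(methoxymethoxy)-4-methyl-6-[4-methoxy-2-(triisopropylsilyloxy)-6-(triisopropylsilyloxymethyl)phenoxy]benzoate | COC(=O)c1c(OCOC)cc(C)cc1Oc1c(O[Si](C(C)C)(C(C)C)C(C)C)cc(OC)cc1CO[Si](C(C)C)(C(C)C)C(C)C | intermediate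
27 | methyl 2-hydroxy-6-[2-(hydroxymethyl)-4-methoxy-6-(triisopropylsilyloxy)phenoxy]-4-methylbenzoate | COC(=O)c1c(O)cc(C)cc1Oc1c(O[Si](C(C)C)(C(C)C)C(C)C)cc(OC)cc1CO | intermediate
28 | methyl 2-[2-(acetoxymethyl)-4-methoxy-6-(triisopropylsilyloxy)phenoxy]-6-hydroxy-4-methylbenzoate | COC(=O)c1c(O)cc(C)cc1Oc1c(O[Si](C(C)C)(C(C)C)C(C)C)cc(OC)cc1COC(C)=O | intermediate
29 | betaethrin A, methyl 2-[2-(acetoxymethyl)-6-hydroxy-4-methoxyphenoxy]-6-hydroxy-4-methylbenzoate | COC(=O)c1c(O)cc(C)cc1Oc1c(O)cc(OC)cc1COC(C)=O | target

**Step count**

Total steps: 15. The longest linear sequence is 13 steps (steps 1–7 and 10–15). The cyclobutenone branch (steps 8 and 9) is convergent.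

**Steps most likely to fail**

Step 10 (benzannulation).
- What may go wrong: thermal oligomerisation of the ynol ether before the cyclobutenone has opened, ketene dimerisation outrunning the sterically loaded [2+2] step, and acylation of the new phenol by surplus ketene.
- The fallback sets out from 13 and comes back at 23. It generates the same ketene 19 at room temperature by photochemical Wolff rearrangement, the diazoketone variant of the benzannulation that is known for ynol ethers.
- Commercial 3-methylbut-3-en-2-one is treated with LiN(SiMe3)2 and 2,2,2-trifluoroethyl trifluoroacetate to give 1,1,1-trifluoro-5-methylhex-5-ene-2,4-dione F1.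
- Detrifluoroacetylative diazo transfer with MsN3, Et3N and H2O in MeCN then gives 1-diazo-3-methylbut-3-en-2-one F2.
- Irradiation of F2 (about 300 nm) with 13 in CH2Cl2 should trap 19 as 20 while the ynol ether is still cold. A short period in hot toluene then carries 20 through 21 and 22 to 23.

Step 12 (metalation and carboxylation).
- What may go wrong: inefficient capture of the hindered aryllithium by the chloroformate, second addition to the newly formed ester, and proton return on warming.
- The fallback sets out from 25 and comes back at 26.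
- Dry CO2 is passed into the solution of 25 at −78 °C. This gives lithium 2-(methoxymethoxy)-4-methyl-6-aryloxybenzoate F3, a carboxylate that cannot accept a second aryllithium.
- After exchange of the solvent for DMF, SN2 methylation of F3 with MeI, which is insensitive to the ortho substituents, gives 26 without any acidic work-up that would endanger the MOM group.

Step 7 (ynol ether formation).
- What may go wrong: expulsion of aryloxide from the lithiated vinyl ether (the reverse of the addition in step 4), and hydration or oligomerisation of the terminal ynol ether during work-up and chromatography.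
- The fallback sets out from 12 and comes back at 13.
- The acetylide is intercepted at −78 °C with Me3SiCl to give the C-trimethylsilyl ynol ether F4, which should survive chromatography and storage.
- Catalytic K2CO3 in MeOH–THF at 0 °C releases 13 immediately before step 10, leaving both TIPS ethers in place.

**Further compounds**

F1 | step 10 | 1,1,1-trifluoro-5-methylhex-5-ene-2,4-dione | CC(=C)C(=O)CC(=O)C(F)(F)F
F2 | step 10 | 1-diazo-3-methylbut-3-en-2-one | CC(=C)C(=O)C=[N+]=[N-]
F3 | step 12 | lithium 2-(methoxymethoxy)-4-methyl-6-[4-methoxy-2-(triisopropylsilyloxy)-6-(triisopropylsilyloxymethyl)phenoxy]benzoate | [Li+].[O-]C(=O)c1c(OCOC)cc(C)cc1Oc1c(O[Si](C(C)C)(C(C)C)C(C)C)cc(OC)cc1CO[Si](C(C)C)(C(C)C)C(C)C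
F4 | step 7 | 5-methoxy-1-(triisopropylsilyloxy)-3-(triisopropylsilyloxymethyl)-2-[(trimethylsilyl)ethynyloxy]benzene | C[Si](C)(C)C#COc1c(O[Si](C(C)C)(C(C)C)C(C)C)cc(OC)cc1CO[Si](C(C)C)(C(C)C)C(C)C
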